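**Retrosynthetic overview**
- Target ⇒ C-3 ester (Steglich) ⇒ 3β-allylic alcohol (Luche) ⇒ enone whose 8β-acetate and methyl ester come from opening a cis 8β,12-lactone (3-oxoalloalantolactone).
- Ring A (C4=C5) ⇒ acid-mediated aldol condensation of a monocyclic keto lactone carrying a 3-oxopentyl chain.
- Key disconnection: the C8–O bond of that lactone ⇒ directed γ-C–H lactonisation of a 2-substituted acrylic acid, which sets C-8.
- Acrylic acid ⇒ allylic oxidation of the isopropenyl CH3 of the Michael adduct of (+)-dihydrocarvone and ethyl vinyl ketone; the auxiliary-controlled Michael step sets C-10.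
- Ring order: ring B is bought (C-7 from the chiral pool), then the lactone ring, then ring A; the lactone is opened at the end.

Assumption: (+)-dihydrocarvone is used as the commercial mixture of C-2 epimers (C-2 is planarised in step 1), (E)-3-methylpent-2-enoic acid is bought, and positions are given in eudesmane numbering.

**Step 1**
Reactants: 1 (+)-dihydrocarvone [(2R,5R)-2-methyl-5-(prop-1-en-2-yl)cyclohexan-1-one]; 2 (R)-1-phenylethylamine; 3 ethyl vinyl ketone (pent-1-en-3-one)
Product: 6 (2S,5R)-2-methyl-2-(3-oxopentyl)-5-(prop-1-en-2-yl)cyclohexan-1-one, via ketimine 4 (not isolated), via Michael adduct ketimine 5 (not isolated)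
Conditions: 2, TsOH (cat.), toluene, reflux, Dean–Stark; then 3, THF, 40 °C, 4 d; then 10% aq AcOH, rt
Reagents that add atoms: water (O)
Why: Auxiliary-controlled Michael addition of the more substituted secondary enamine tautomer of the chiral ketimine (d'Angelo asymmetric Michael reaction, aza-ene-like transition state), in which the (R)-1-phenylethyl group controls the face of attack at C-2 and sets the quaternary centre (future C-10) with its methyl cis to the side chain, as in the established route to (+)-α-cyperone; C-7 comes from 1.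

**Step 2**
Reactants: 6 (2S,5R)-2-methyl-2-(3-oxopentyl)-5-(prop-1-en-2-yl)cyclohexan-1-one
Product: 9 2-[(1R,4S)-4-methyl-3-oxo-4-(3-oxopentyl)cyclohexyl]prop-2-enoic acid, via allylic alcohol 7 (not isolated), via enal 8 (not isolated)
Conditions: SeO2 (0.3 equiv), tBuOOH, CH2Cl2, 0 °C to rt; then TEMPO (cat.), NaOCl (cat.), NaClO2, MeCN/phosphate buffer pH 6.7, 35 °C
Reagents that add atoms: selenium dioxide SeO2 (O=[Se]=O); tert-butyl hydroperoxide (CC(C)(C)OO); sodium chlorite NaClO2 ([Na+].[O-]Cl=O)
Why: SeO2 allylic oxidation (ene reaction, then [2,3]-sigmatropic shift) attacks the only alkene and prefers its CH3 over the ring CH, and the alcohol/enal mixture converges on the acid in a TEMPO/chlorite oxidation that spares the ketones and the 1,1-disubstituted alkene; no stereocentre is touched.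

**Step 3**
Reactants: 9 2-[(1R,4S)-4-methyl-3-oxo-4-(3-oxopentyl)cyclohexyl]prop-2-enoic acid
Product: 10 (3aR,6R,7aR)-6-methyl-3-methylidene-6-(3-oxopentyl)-3a,4,7,7a-tetrahydro-1-benzofuran-2,5(3H,6H)-dione
Conditions: Cu(OTf)2 (2.5 equiv), Li2CO3 (1.5 equiv), MeCN (0.02 M), 390 nm LEDs, 25 °C, argon
Reagents that add atoms: none
Why: Proposed new method: the copper carboxylate of 9 is excited at 390 nm (ligand-to-metal charge transfer) to monovalent copper and a 2-alkylacryloyloxy radical, which like an aroyloxy radical loses CO2 only slowly (a vinyl radical would result) and instead abstracts hydrogen through a six-membered transition state (1,5-hydrogen atom transfer); only the two γ-CH2 groups are in reach, and the electrophilic oxygen radical avoids the α-keto CH2 (C-6) in favour of the unactivated C-8 CH2; the C-8 radical is captured by a second divalent copper and C–O reductive elimination from the trivalent copper alkyl carboxylate closes the γ-lactone, the short planar acrylate tether reaching only the lobe syn to the C-7 side chain, which sets C-8 as the cis (8β) C–O bond; closest known reaction type: oxidative lactonisation of 2-alkylbenzoic acids to phthalides via aroyloxy radicals and 1,5-hydrogen transfer, together with copper-carboxylate charge-transfer photochemistry of benzoic acids.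

**Step 4**
Reactants: 10 (3aR,6R,7aR)-6-methyl-3-methylidene-6-(3-oxopentyl)-3a,4,7,7a-tetrahydro-1-benzofuran-2,5(3H,6H)-dione
Product: 11 (3aR,8aR,9aR)-5,8a-dimethyl-3-methylidene-3a,4,7,8,8a,9-hexahydronaphtho[2,3-b]furan-2,6(3H,9aH)-dione (3-oxoalloalantolactone)
Conditions: TsOH·H2O (0.2 equiv), toluene, reflux, Dean–Stark
Reagents that add atoms: none
Why: Acid-catalysed intramolecular aldol condensation (second stage of a Robinson annulation): the enol of the ethyl ketone attacks the ring ketone and dehydration gives the tetrasubstituted C4=C5 enone, under conditions that spare the base-sensitive α-methylene lactone; no stereocentre is changed.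

**Step 5**
Reactants: 11 (3aR,8aR,9aR)-5,8a-dimethyl-3-methylidene-3a,4,7,8,8a,9-hexahydronaphtho[2,3-b]furan-2,6(3H,9aH)-dione
Product: 14 methyl 2-[(2R,3R,4aR)-3-acetoxy-4a,8-dimethyl-7-oxo-1,2,3,4,4a,5,6,7-octahydronaphthalen-2-yl]prop-2-enoate, via potassium hydroxy carboxylate 12 (not isolated), via hydroxy methyl ester 13 (not isolated)
Conditions: KOH (1.05 equiv), THF/H2O, 0 °C; evaporate; MeI, DMF, rt; evaporate; Ac2O, DMAP, pyridine, 0 °C to rt
Reagents that add atoms: potassium hydroxide KOH ([K+].[OH-]); iodomethane (CI); acetic anhydride (CC(=O)OC(C)=O)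
Why: Saponification of the strained α-methylene γ-lactone cleaves the acyl C–O bond so C-8 keeps its configuration, SN2 O-methylation of the carboxylate follows, and DMAP-catalysed acetylation caps the axial alcohol before it can relactonise (relactonised material is simply recovered 11).

**Step 6**
Reactants: 14 methyl 2-[(2R,3R,4aR)-3-acetoxy-4a,8-dimethyl-7-oxo-1,2,3,4,4a,5,6,7-octahydronaphthalen-2-yl]prop-2-enoate
Product: 15 methyl 2-[(2R,3R,4aR,7S)-3-acetoxy-7-hydroxy-4a,8-dimethyl-1,2,3,4,4a,5,6,7-octahydronaphthalen-2-yl]prop-2-enoate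
Conditions: NaBH4, CeCl3·7H2O, MeOH, −40 °C
Reagents that add atoms: none
Why: Luche 1,2-reduction, in which hydride adds axially to the enone carbonyl from the α face, anti to the angular methyl, giving the pseudo-equatorial 3β alcohol (S at that carbon) while the esters, acetate and acrylate are untouched at low temperature.

**Step 7**
Reactants: 15 methyl 2-[(2R,3R,4aR,7S)-3-acetoxy-7-hydroxy-4a,8-dimethyl-1,2,3,4,4a,5,6,7-octahydronaphthalen-2-yl]prop-2-enoate; 16 (E)-3-methylpent-2-enoic acid
Product: 17 methyl 2-[(2R,3R,4aR,7S)-3-acetoxy-4a,8-dimethyl-7-{[(2E)-3-methylpent-2-enoyl]oxy}-1,2,3,4,4a,5,6,7-octahydronaphthalen-2-yl]prop-2-enoate (CNP0118541.1)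
Conditions: 16 (1.5 equiv), DCC, DMAP (cat.), CH2Cl2, 0 °C to rt
Reagents that add atoms: none
Why: Steglich esterification (carbodiimide activation, acyl transfer through DMAP) forms the ester at the alcohol oxygen, so C-3 keeps its configuration and the E geometry of the acid is preserved.

**Compound list**
1 | (+)-dihydrocarvone, (2R,5R)-2-methyl-5-(prop-1-en-2-yl)cyclohexan-1-one (commercial, contains the C-2 epimer) | C=C(C)[C@H]1CC(=O)[C@H](C)CC1 | starting material
2 | (R)-1-phenylethylamine | C[C@@H](N)c1ccccc1 | starting material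
3 | ethyl vinyl ketone (pent-1-en-3-one) | C=CC(=O)CC | starting material
4 | (5R)-2-methyl-N-[(1R)-1-phenylethyl]-5-(prop-1-en-2-yl)cyclohexan-1-imine (C-2 epimers, in equilibrium with the secondary enamine) | C=C(C)[C@H]1CC(=N[C@H](C)c2ccccc2)C(C)CC1 | intermediate
5 | 1-[(1S,4R)-1-methyl-2-{[(1R)-1-phenylethyl]imino}-4-(prop-1-en-2-yl)cyclohexyl]pentan-3-one | C=C(C)[C@H]1CC(=N[C@H](C)c2ccccc2)[C@](C)(CCC(=O)CC)CC1 | intermediate
6 | (2S,5R)-2-methyl-2-(3-oxopentyl)-5-(prop-1-en-2-yl)cyclohexan-1-one | C=C(C)[C@H]1CC(=O)[C@](C)(CCC(=O)CC)CC1 | intermediate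
7 | (2S,5R)-5-(3-hydroxyprop-1-en-2-yl)-2-methyl-2-(3-oxopentyl)cyclohexan-1-one | C=C(CO)[C@H]1CC(=O)[C@](C)(CCC(=O)CC)CC1 | intermediate
8 | 2-[(1R,4S)-4-methyl-3-oxo-4-(3-oxopentyl)cyclohexyl]prop-2-enal | C=C(C=O)[C@H]1CC(=O)[C@](C)(CCC(=O)CC)CC1 | intermediate
9 | 2-[(1R,4S)-4-methyl-3-oxo-4-(3-oxopentyl)cyclohexyl]prop-2-enoic acid | C=C(C(=O)O)[C@H]1CC(=O)[C@](C)(CCC(=O)CC)CC1 | intermediate
10 | (3aR,6R,7aR)-6-methyl-3-methylidene-6-(3-oxopentyl)-3a,4,7,7a-tetrahydro-1-benzofuran-2,5(3H,6H)-dione (cis-fused lactone) | C=C3[C@H]1CC(=O)[C@](C)(CCC(=O)CC)C[C@H]1OC3=O | intermediate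
11 | (3aR,8aR,9aR)-5,8a-dimethyl-3-methylidene-3a,4,7,8,8a,9-hexahydronaphtho[2,3-b]furan-2,6(3H,9aH)-dione (3-oxoalloalantolactone) | C=C3[C@H]1CC2=C(C)C(=O)CC[C@]2(C)C[C@H]1OC3=O | intermediate
12 | potassium 2-[(2R,3R,4aR)-3-hydroxy-4a,8-dimethyl-7-oxo-1,2,3,4,4a,5,6,7-octahydronaphthalen-2-yl]prop-2-enoate | [K+].C=C(C(=O)[O-])[C@H]1CC2=C(C)C(=O)CC[C@]2(C)C[C@H]1O | intermediate
13 | methyl 2-[(2R,3R,4aR)-3-hydroxy-4a,8-dimethyl-7-oxo-1,2,3,4,4a,5,6,7-octahydronaphthalen-2-yl]prop-2-enoate | C=C(C(=O)OC)[C@H]1CC2=C(C)C(=O)CC[C@]2(C)C[C@H]1O | intermediate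
14 | methyl 2-[(2R,3R,4aR)-3-acetoxy-4a,8-dimethyl-7-oxo-1,2,3,4,4a,5,6,7-octahydronaphthalen-2-yl]prop-2-enoate | C=C(C(=O)OC)[C@H]1CC2=C(C)C(=O)CC[C@]2(C)C[C@H]1OC(C)=O | intermediate
15 | methyl 2-[(2R,3R,4aR,7S)-3-acetoxy-7-hydroxy-4a,8-dimethyl-1,2,3,4,4a,5,6,7-octahydronaphthalen-2-yl]prop-2-enoate | C=C(C(=O)OC)[C@H]1CC2=C(C)[C@@H](O)CC[C@]2(C)C[C@H]1OC(C)=O | intermediate
16 | (E)-3-methylpent-2-enoic acid | CC/C(C)=C/C(=O)O | starting material
17 | methyl 2-[(2R,3R,4aR,7S)-3-acetoxy-4a,8-dimethyl-7-{[(2E)-3-methylpent-2-enoyl]oxy}-1,2,3,4,4a,5,6,7-octahydronaphthalen-2-yl]prop-2-enoate | C=C(C(=O)OC)[C@H]1CC2=C(C)[C@@H](OC(=O)/C=C(\C)CC)CC[C@]2(C)C[C@H]1OC(C)=O | target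

**Step count and risks**
Total step count: 7. Longest linear sequence: 7 steps (1 to 17).

The three steps most likely to fail:

Step 3 (the new C–H lactonisation). The risks are hydrogen abstraction at C-6, decarboxylation of the acyloxy radical and some trans ring fusion. The fallback uses known amidyl-radical lactone chemistry (Hofmann–Löffler–Freytag type, hypervalent iodine variant). It sets out from acid 9, which is converted (iBuOCOCl, N-methylmorpholine, THF, −15 °C; then aqueous NH3) into 2-[(1R,4S)-4-methyl-3-oxo-4-(3-oxopentyl)cyclohexyl]prop-2-enamide F1. PhI(OAc)2 and I2 in CH2Cl2 under visible light generate the amidyl radical, which abstracts the same C-8 hydrogen by 1,5-transfer; iodine transfer anti to the side chain and ring closure through the amide oxygen give the cis iminolactone (3aR,6R,7aR)-2-imino-6-methyl-3-methylidene-6-(3-oxopentyl)hexahydro-1-benzofuran-5(4H)-one F2. Aqueous acetic acid hydrolyses this to keto lactone 10, where the route is rejoined.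

Step 2 (SeO2 oxidation beside two ketones, telescoped). The risks are α-oxidation of the ketones and a poor alcohol/enal mass balance. The fallback sets out from diketone 6: ene-type allylic chlorination with hypochlorous acid (Ca(OCl)2, solid CO2, CH2Cl2/H2O, 0 °C) gives (2S,5R)-5-(3-chloroprop-1-en-2-yl)-2-methyl-2-(3-oxopentyl)cyclohexan-1-one F3. Kornblum oxidation (NaHCO3, DMSO, 60 °C) then gives enal 8, where the route is rejoined; 8 is taken on to 9 with NaClO2 (NaH2PO4, 2-methylbut-2-ene, tBuOH/H2O).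

Step 4 (acid-mediated closure of ring A beside the α-methylene lactone). The risks are migration of the exocyclic alkene into the lactone ring and sluggish cyclisation. The fallback sets out from keto lactone 10 and reverses the order of events. KOH (3 equiv) in MeOH/H2O at 50 °C first saponifies the lactone to potassium 2-[(1R,2R,4R)-2-hydroxy-4-methyl-5-oxo-4-(3-oxopentyl)cyclohexyl]prop-2-enoate F4, in which the acrylate is protected as its carboxylate. The same base then closes ring A by aldol condensation, which gives carboxylate 12 directly; the route is rejoined there (MeI, then Ac2O as in step 5) and 11 is bypassed.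

**Further compounds**
F1 | step 3 | 2-[(1R,4S)-4-methyl-3-oxo-4-(3-oxopentyl)cyclohexyl]prop-2-enamide | C=C(C(N)=O)[C@H]1CC(=O)[C@](C)(CCC(=O)CC)CC1
F2 | step 3 | (3aR,6R,7aR)-2-imino-6-methyl-3-methylidene-6-(3-oxopentyl)hexahydro-1-benzofuran-5(4H)-one | C=C3[C@H]1CC(=O)[C@](C)(CCC(=O)CC)C[C@H]1OC3=N
F3 | step 2 | (2S,5R)-5-(3-chloroprop-1-en-2-yl)-2-methyl-2-(3-oxopentyl)cyclohexan-1-one | C=C(CCl)[C@H]1CC(=O)[C@](C)(CCC(=O)CC)CC1
F4 | step 4 | potassium 2-[(1R,2R,4R)-2-hydroxy-4-methyl-5-oxo-4-(3-oxopentyl)cyclohexyl]prop-2-enoate | [K+].C=C(C(=O)[O-])[C@H]1CC(=O)[C@](C)(CCC(=O)CC)C[C@H]1O
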